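## The problem

The target is a trans-2,3-diaryl-2,3-dihydrobenzofuran. The dihydrofuran ring is fused to ring A, which carries a hydroxyl at C4 and an (E)-4-hydroxystyryl arm at C6. C2 bears a 2,4-dihydroxyphenyl group (ring B) and C3 a 3,5-dihydroxyphenyl group (ring C). No further ring has to be built, so the difficulty lies in the two adjacent stereocentres C2 (S) and C3 (S) and in attaching three differently oxygenated arenes to them.

The two centres are unequal. C2 is a benzylic ether carbon next to an ortho,para-dioxygenated ring and can ionise, so it can be corrected towards the more stable trans arrangement once C3 is fixed. C3 carries only carbon substituents and nothing else in the molecule can correct it. The absolute configuration at C3 is therefore the real task: C3 can control C2, but not the reverse.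

The sensitive points are:
- six phenols, which must stay masked until the end;
- the E-stilbene, which excludes hydrogenation, light and strong electrophiles;
- the acid-labile C2–O1 bond;
- the doubly benzylic C3–H, which under strong base could open the ring by β-elimination of the phenoxide.

The feature that opens the plan is that C2 and C3 are the two carbons of the C2=C3 enol-ether bond of a benzofuran, each carrying one aryl group on opposite faces. This is the imprint of an anti 1,2-diarylation of that bond. C2–H is the most acidic position of a benzofuran and C3 the nucleophilic one, so the bond can be armed as a boron ate complex at C2 and attacked at C3 by an arylpalladium electrophile.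

## Retrosynthesis

**18 from 17 (six O–CH3 bonds).** Target 18 is traced to its hexamethyl ether 17. Methyl ethers are the only common phenol mask that survives every earlier operation (organolithium, hot carbonate, copper at high temperature, palladium, fluoride). Benzyl ethers are held in reserve: they need hydrogenolysis, which the stilbene forbids, or a Lewis acid of their own and extra steps on each component. The forward step must cleave six ethers with a boron trihalide without harming the alkene or C2. Two structural points help. The styryl arm at C6 is too far from ring C for the acid-induced ring closure known for stilbene dimers whose arm sits next to C3. Any heterolysis of C2–O1 can only return to the trans ring under the control of the untouched C3.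

**17 from 16 (C2–H from C2–B).** The hydrogen at C2 is traced to a boron substituent in tertiary boronic ester 16. This cut is what allows the neighbouring C2–aryl bond to be made by a 1,2-shift from boron. The forward step must replace boron by hydrogen with retention, which puts H cis to ring C and leaves the two aryl groups trans.

**16 from 10, 13 and 12 (C2–aryl and C3–aryl).** Both aryl–carbon bonds are cut in one operation. What remains is the flat, achiral benzofuran 10, the boronic ester 13 (ring B) and the aryl triflate 12 (ring C). Compared with cuts inside the heterocycle (O1–C2, C2–C3 or C3–C3a), this one removes both stereocentres and two of the four arenes at once and leaves fragments that are bought or made in one step. The forward reaction must choose one face of C2=C3 under catalyst control, deliver ring B to C2 and ring C to C3 in an anti sense, and avoid simple biaryl coupling.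

**12 from 11; 13 purchased.** The triflate 12 comes from phenol 11 by O-sulfonylation. The boronic ester 13 is an article of commerce. No selectivity question arises.

**10 from 9, 8 and 6 (the furan ring).** The C2–H of 10 is traced to a carboxyl group (acid 9, ester 8) that serves as a traceless activator. The furan ring of 8 is cut at O1–C2 and C2=C3 back to salicylaldehyde 6, that is, to a phenol alkylation and an intramolecular aldol condensation with an α-bromoacetate. Acid cyclisation of an aryloxyacetaldehyde acetal would have to choose between two ortho positions of a 3-methoxy-5-styrylphenol and would expose the stilbene to strong acid. Here the formyl group of 6 fixes the regiochemistry.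

**6 from 5 and 3 (one O–CH3, then C–CHO).** The free phenol of 6 comes from dimethoxy aldehyde 5 by cleaving one methoxy group, which the adjacent formyl group singles out by chelation. The formyl carbon of 5 is cut back to the bromine of stilbene 3, whose position between the two methoxy groups is fixed in the starting material. The forward sequence needs a halogen–metal exchange that is faster than attack on the stilbene.

**3 from 1 and 2 (the stilbene C=C).** The alkene is cut into aldehyde 1 and benzylic phosphonate 2. A phosphonate olefination is preferred to a Heck coupling of the aryl bromide because it leaves the bromine for the next step and gives the E-alkene without regioisomers.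

## Roads not taken

**Alternative 1: late benzannulation to build ring C.** The cut removes the three bonds of the resorcinol ring. Forward, cyclobutenone A1 is heated with an alkoxyalkyne; electrocyclic opening to a vinylketene, [2+2] addition, a second opening and 6π closure (Danheiser benzannulation) would give phenol ether A2.
- Merits: ring C arrives with its 1,3,5-oxygen pattern fixed by mechanism; no metal and no coupling at the hindered C3 are needed; every reaction type is known.
- Weak points: the stereochemical problem is not solved but moved. A1 must already hold C2 and C3 trans and enantiopure. The C3–H of A1 sits on the β-carbon of an enone and is open to epimerisation on heating. The bromine still has to be exchanged for the styryl arm, and two different oxygen masks have to be removed.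
- Comparison: the chosen plan is less certain in method, but it sets both stereocentres and attaches two arenes in one catalytic step and is several steps shorter.

**Alternative 2: flavanone ring contraction.** The cut is C3–C3a. Forward, flavanone A3 is oxidised by a trivalent iodine reagent in acidic orthoformate; ring A migrates from the ketal carbon to the neighbouring carbon, and the contracted ester A4 results, trans by control from C2.
- Merits: enantioenriched flavanones are accessible by known conjugate additions; the contraction is a known reaction; the ester is a flexible handle.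
- Weak points: the ester must still be turned into ring C, which costs several steps and passes through a C3 radical or enolate. The contraction runs in strong acid, while C2 of A3 is a benzylic ether next to an ortho,para-dimethoxyphenyl ring; reversible opening to the chalcone would erase the only stereocentre present. The electron-rich ring B can compete with ring A as the migrating group. The styryl arm again comes late.
- Comparison: this road uses only known chemistry, a real advantage in method risk. The chosen plan sets against it a shorter sequence and the fact that chirality is never stored at an ionisable centre under strongly acidic, oxidising conditions.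

**Alternative 3: [4+1] annulation of a sulfonium ylide with an ortho-quinone methide.** The cuts are C2–C3 and O1–C2. Forward, a carbonate base turns sulfone A5 into the ortho-quinone methide and a chiral benzylic sulfonium salt such as A6 (used as whichever enantiomer delivers the 3S product) into its ylide; conjugate addition and displacement of the sulfide by the phenoxide close the ring to A7, which is identical with 17.
- Merits: the ring and both stereocentres form in one convergent step; trans selectivity is inherent; no boron has to be removed; A5 is reachable from salicylaldehyde 6. The overall count is equal to or one step below that of the chosen plan, so in step economy this road is at least as good.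
- Weak points: the centre that cannot be corrected, C3, is set by the facial choice of a semi-stabilised ylide adding to a hindered, electron-rich quinone methide. A stoichiometric chiral sulfide must exert this control from a distance, and betaine reversibility can erode it. The quinone methide can also dimerise.
- Comparison: the chosen plan sets against this a catalytic chiral controller bound directly to C3, an anti relationship enforced by mechanism, and three components that can be varied independently.

Key step: step 8

Assumption: the (S,S,R,R) form of the ferrocenyl bisphosphine named in step 8 is taken to favour the face of C2=C3 that leads to 3S; if the opposite sense is found, the mirror-image ligand is used with no other change.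

## Route

Step 1
Reactants: 1 4-bromo-3,5-dimethoxybenzaldehyde; 2 diethyl (4-methoxybenzyl)phosphonate
Product: 3 2-bromo-1,3-dimethoxy-5-[(E)-4-methoxystyryl]benzene
Conditions: KOtBu, THF, 0 to 23 °C
Reagents that add atoms: none
Why: Horner–Wadsworth–Emmons olefination of a non-enolisable aryl aldehyde with a benzylic phosphonate anion; the E-stilbene should be strongly favoured, and the aryl bromide is inert to KOtBu.

Step 2
Reactants: 3 2-bromo-1,3-dimethoxy-5-[(E)-4-methoxystyryl]benzene
Product: 5 2,6-dimethoxy-4-[(E)-4-methoxystyryl]benzaldehyde, via aryllithium 4 (not isolated)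
Conditions: n-BuLi, THF, −78 °C; DMF, −78 to 0 °C; aq. NH4Cl
Reagents that add atoms: N,N-dimethylformamide, CN(C)C=O
Why: Bromine–lithium exchange at −78 °C is much faster than carbolithiation of the stilbene; aryllithium 4, flanked by two methoxy groups, is formylated by DMF (Bouveault-type formylation) exactly between the two ethers.

Step 3
Reactants: 5 2,6-dimethoxy-4-[(E)-4-methoxystyryl]benzaldehyde
Product: 6 2-hydroxy-6-methoxy-4-[(E)-4-methoxystyryl]benzaldehyde
Conditions: BCl3 (1.2 equiv), CH2Cl2, −78 to 0 °C; H2O
Reagents that add atoms: none
Why: Chelation-controlled mono-demethylation: BCl3 bound to the formyl oxygen cleaves one ortho methoxy group through a six-membered chelate, the resulting aryloxyboron chelate resists a second cleavage, and the remote 4-methoxyphenyl ether is not activated at this temperature.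

Step 4
Reactants: 6 2-hydroxy-6-methoxy-4-[(E)-4-methoxystyryl]benzaldehyde
Product: 8 ethyl 4-methoxy-6-[(E)-4-methoxystyryl]benzofuran-2-carboxylate, via aryloxyacetate aldehyde 7 (not isolated)
Conditions: BrCH2CO2Et, K2CO3, DMF, 23 then 120 °C
Reagents that add atoms: ethyl bromoacetate, CCOC(=O)CBr
Why: Phenoxide O-alkylation followed in the same flask by intramolecular aldol condensation of the ester α-carbon onto the ortho formyl group and dehydration (benzofuran-2-carboxylate annulation of salicylaldehydes); the formyl position fixes the regiochemistry.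

Step 5
Reactants: 8 ethyl 4-methoxy-6-[(E)-4-methoxystyryl]benzofuran-2-carboxylate
Product: 9 4-methoxy-6-[(E)-4-methoxystyryl]benzofuran-2-carboxylic acid
Conditions: NaOH, THF/EtOH/H2O, 60 °C; then aq. HCl
Reagents that add atoms: sodium hydroxide, [Na+].[OH-]
Why: Ester saponification by acyl–oxygen cleavage; nothing else in 8 is base-labile.

Step 6
Reactants: 9 4-methoxy-6-[(E)-4-methoxystyryl]benzofuran-2-carboxylic acid
Product: 10 4-methoxy-6-[(E)-4-methoxystyryl]benzofuran
Conditions: Cu powder (0.3 equiv), quinoline, 190 °C, argon
Reagents that add atoms: none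
Why: Copper-mediated protodecarboxylation of a heteroaryl-2-carboxylic acid through a 2-benzofuranylcopper species that is protonated in the medium, the standard way to 2-unsubstituted benzofurans.

Step 7
Reactants: 11 3,5-dimethoxyphenol
Product: 12 3,5-dimethoxyphenyl trifluoromethanesulfonate
Conditions: Tf2O, pyridine, CH2Cl2, 0 °C
Reagents that add atoms: trifluoromethanesulfonic anhydride, O=S(=O)(OS(=O)(=O)C(F)(F)F)C(F)(F)F
Why: O-sulfonylation of a phenol; a triflate is chosen so that no halide enters the key step.

Step 8
Reactants: 10 4-methoxy-6-[(E)-4-methoxystyryl]benzofuran; 13 2-(2,4-dimethoxyphenyl)-4,4,5,5-tetramethyl-1,3,2-dioxaborolane; 12 3,5-dimethoxyphenyl trifluoromethanesulfonate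
Product: 16 2-[(2S,3S)-2-(2,4-dimethoxyphenyl)-3-(3,5-dimethoxyphenyl)-4-methoxy-6-[(E)-4-methoxystyryl]-2,3-dihydrobenzofuran-2-yl]-4,4,5,5-tetramethyl-1,3,2-dioxaborolane, via 2-lithiobenzofuran 14 (not isolated), via lithium boronate complex 15 (not isolated)
Conditions: 10, n-BuLi (1.05 equiv), THF, −78 °C; 13, −78 to 23 °C; then Pd(OAc)2 (5 mol %), (S,S)-1,1′-bis[bis(4-methoxy-3,5-dimethylphenyl)phosphino]-2,2′-bis[(R)-α-(dimethylamino)benzyl]ferrocene (6 mol %), 12 (1.2 equiv), THF, 60 °C; rapid filtration through deactivated silica
Reagents that add atoms: none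
Why: Proposed new method: C2 lithiation of 10 and capture by 13 give the four-coordinate boronate 15, whose anionic boron makes C3 of the C2=C3 enol-ether bond strongly nucleophilic; oxidative addition of 12 to zerovalent palladium gives a cationic divalent arylpalladium that binds this π-bond, the 2,4-dimethoxyphenyl group shifts from boron to C2 antiperiplanar to the forming C3–Pd bond (1,2-metallate rearrangement), and stereoretentive reductive elimination puts the 3,5-dimethoxyphenyl group on C3 from the palladium face. The closest known reaction types are the palladium-catalysed conjunctive cross-coupling of alkenylboron ate complexes with aryl triflates and the dearomative three-component coupling of 2-indolylboronate complexes with allylpalladium electrophiles; the extension is the pairing of a benzofuran-derived ate complex with an aryl electrophile. No ring is closed; the furan ring is dearomatised. C3 (S) is set by the ferrocenyl bisphosphine, which selects the π-face on which palladium binds. C2 (S) follows from C3, because migration is anti to palladium and reductive elimination is retentive, so the two aryl groups must be trans and boron cis to the C3 aryl group. The conjunctive path must beat direct Suzuki–Miyaura transmetallation; the halide-free medium (n-BuLi-derived ate complex, triflate electrophile) and the wide-bite-angle bisphosphine, which keep palladium cationic and π-acidic, should secure this. The arylpalladium must choose C2=C3 over the stilbene, which the anionic activation of the ate-complex alkene against a neutral 1,2-diarylethene should ensure. Reductive elimination must beat β-elimination, which is helped by the quaternary C2 and by the ring holding O1 out of the syn-coplanar geometry needed for β-alkoxide loss.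

Step 9
Reactants: 16 2-[(2S,3S)-2-(2,4-dimethoxyphenyl)-3-(3,5-dimethoxyphenyl)-4-methoxy-6-[(E)-4-methoxystyryl]-2,3-dihydrobenzofuran-2-yl]-4,4,5,5-tetramethyl-1,3,2-dioxaborolane
Product: 17 (2S,3S)-2-(2,4-dimethoxyphenyl)-3-(3,5-dimethoxyphenyl)-4-methoxy-6-[(E)-4-methoxystyryl]-2,3-dihydrobenzofuran
Conditions: n-Bu4NF·3H2O (2 equiv), toluene, 45 °C
Reagents that add atoms: none
Why: Fluoride-promoted protodeboronation of a tertiary benzylic boronic ester: the fluoroborate complex is protonated at carbon by hydrogen-bonded water from the boron face (retentive electrophilic substitution), a reaction type established for tertiary benzylic and α-heteroatom-substituted boronic esters; retention places H cis to the C3 aryl group, which is also the thermodynamically preferred C2 configuration.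

Step 10
Reactants: 17 (2S,3S)-2-(2,4-dimethoxyphenyl)-3-(3,5-dimethoxyphenyl)-4-methoxy-6-[(E)-4-methoxystyryl]-2,3-dihydrobenzofuran
Product: 18 4-[(2S,3S)-3-(3,5-dihydroxyphenyl)-4-hydroxy-6-[(E)-4-hydroxystyryl]-2,3-dihydrobenzofuran-2-yl]benzene-1,3-diol
Conditions: BBr3 (excess), CH2Cl2, −78 to 0 °C; MeOH, then H2O
Reagents that add atoms: none
Why: Exhaustive aryl methyl ether cleavage by BBr3 (Lewis adduct formation, then bromide attack at methyl); no stereocentre is formed, C3 is inert to the reagent, C2 can only re-close to the favoured trans ring if it ionises, and resveratrol-type E-stilbenes tolerate these conditions.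

## Compound list

1 | 4-bromo-3,5-dimethoxybenzaldehyde | COc1cc(C=O)cc(OC)c1Br | starting material
2 | diethyl (4-methoxybenzyl)phosphonate | CCOP(=O)(Cc1ccc(OC)cc1)OCC | starting material
3 | 2-bromo-1,3-dimethoxy-5-[(E)-4-methoxystyryl]benzene | COc1ccc(/C=C/c2cc(OC)c(Br)c(OC)c2)cc1 | intermediate
4 | {2,6-dimethoxy-4-[(E)-4-methoxystyryl]phenyl}lithium | COc1ccc(/C=C/c2cc(OC)c([Li])c(OC)c2)cc1 | intermediate
5 | 2,6-dimethoxy-4-[(E)-4-methoxystyryl]benzaldehyde | COc1ccc(/C=C/c2cc(OC)c(C=O)c(OC)c2)cc1 | intermediate
6 | 2-hydroxy-6-methoxy-4-[(E)-4-methoxystyryl]benzaldehyde | COc1ccc(/C=C/c2cc(O)c(C=O)c(OC)c2)cc1 | intermediate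
7 | ethyl 2-{2-formyl-3-methoxy-5-[(E)-4-methoxystyryl]phenoxy}acetate | CCOC(=O)COc1cc(/C=C/c2ccc(OC)cc2)cc(OC)c1C=O | intermediate
8 | ethyl 4-methoxy-6-[(E)-4-methoxystyryl]benzofuran-2-carboxylate | CCOC(=O)c1cc2c(OC)cc(/C=C/c3ccc(OC)cc3)cc2o1 | intermediate
9 | 4-methoxy-6-[(E)-4-methoxystyryl]benzofuran-2-carboxylic acid | OC(=O)c1cc2c(OC)cc(/C=C/c3ccc(OC)cc3)cc2o1 | intermediate
10 | 4-methoxy-6-[(E)-4-methoxystyryl]benzofuran | COc1ccc(/C=C/c2cc(OC)c3ccoc3c2)cc1 | intermediate
11 | 3,5-dimethoxyphenol | COc1cc(O)cc(OC)c1 | starting material
12 | 3,5-dimethoxyphenyl trifluoromethanesulfonate | COc1cc(OC)cc(OS(=O)(=O)C(F)(F)F)c1 | intermediate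
13 | 2-(2,4-dimethoxyphenyl)-4,4,5,5-tetramethyl-1,3,2-dioxaborolane | COc1ccc(B2OC(C)(C)C(C)(C)O2)c(OC)c1 | starting material
14 | {4-methoxy-6-[(E)-4-methoxystyryl]benzofuran-2-yl}lithium | [Li]c1cc2c(OC)cc(/C=C/c3ccc(OC)cc3)cc2o1 | intermediate
15 | lithium (2,4-dimethoxyphenyl){4-methoxy-6-[(E)-4-methoxystyryl]benzofuran-2-yl}(pinacolato)borate | [Li+].COc1ccc(/C=C/c2cc(OC)c3cc([B-]4(c5ccc(OC)cc5OC)OC(C)(C)C(C)(C)O4)oc3c2)cc1 | intermediate
16 | 2-[(2S,3S)-2-(2,4-dimethoxyphenyl)-3-(3,5-dimethoxyphenyl)-4-methoxy-6-[(E)-4-methoxystyryl]-2,3-dihydrobenzofuran-2-yl]-4,4,5,5-tetramethyl-1,3,2-dioxaborolane | COc1ccc(/C=C/c2cc(OC)c3c(c2)O[C@](B2OC(C)(C)C(C)(C)O2)(c2ccc(OC)cc2OC)[C@H]3c2cc(OC)cc(OC)c2)cc1 | intermediate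
17 | (2S,3S)-2-(2,4-dimethoxyphenyl)-3-(3,5-dimethoxyphenyl)-4-methoxy-6-[(E)-4-methoxystyryl]-2,3-dihydrobenzofuran | COc1ccc(/C=C/c2cc(OC)c3c(c2)O[C@H](c2ccc(OC)cc2OC)[C@H]3c2cc(OC)cc(OC)c2)cc1 | intermediate
18 | 4-[(2S,3S)-3-(3,5-dihydroxyphenyl)-4-hydroxy-6-[(E)-4-hydroxystyryl]-2,3-dihydrobenzofuran-2-yl]benzene-1,3-diol (CNP0156611.2) | Oc1ccc(/C=C/c2cc(O)c3c(c2)O[C@H](c2ccc(O)cc2O)[C@H]3c2cc(O)cc(O)c2)cc1 | target

## Step count and least certain steps

Total: 10 steps. Longest linear sequence: 9 steps (steps 1 to 6, then 8, 9 and 10); step 7 is a one-step branch.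

**Step 8 (key step, proposed new method).** Three things are most likely to go wrong. The ate complex may transmetallate directly to palladium, so that biaryl coupling outruns the metallate shift. The ligand may discriminate poorly between the faces of a flat heteroarene whose C3 is flanked by the C4 methoxy group. The arylpalladium may insert into the stilbene.

The fallback uses known chemistry and no boron; it sets out from salicylaldehyde 6 and rejoins at 17. Mitsunobu etherification of 6 with 2,4-dimethoxybenzyl alcohol (PPh3, diisopropyl azodicarboxylate) would give 2-[(2,4-dimethoxybenzyl)oxy]-6-methoxy-4-[(E)-4-methoxystyryl]benzaldehyde F1. Addition of 3,5-(MeO)2C6H3MgBr would give the diarylmethanol F2, MnO2 oxidation the diaryl ketone F3, and hydrazine hydrate in hot ethanol the hydrazone F4. Oxidation of F4 with MnO2 generates the diaryldiazomethane F5. With Rh2(S-PTAD)4, dirhodium tetrakis[(S)-(1-adamantyl)(phthalimido)acetate], or its antipode, chosen to give 3S, F5 should undergo enantioselective donor/donor carbene insertion into the benzylic O–CH2 bond. On the precedent of this reaction class, the product is expected to be the 2,3-cis dihydrobenzofuran F6. Catalytic CF3CO2H in CH2Cl2 then equilibrates C2 through its benzylic cation to the trans isomer 17, with C3 as the controlling centre.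

**Step 9.** The hindered, electron-rich tertiary boronic ester may react sluggishly, or C2 may lose stereochemical fidelity if a free carbanion intervenes, which would be protonated anti to ring C. The fallback gives up stereoretention and relies on thermodynamic correction; it sets out from 16 and rejoins at 17. In-situ transesterification with a catechol borate gives the catechol boronic ester F7. A radical chain reduction with 4-tert-butylcatechol as hydrogen donor replaces boron by hydrogen through the C2 radical. The resulting mixture of 17 and its C2 epimer F6 is equilibrated with catalytic CF3CO2H to 17; C3 is never touched.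

**Step 10.** The C2 benzylic cation formed by heterolysis of C2–O1 may be captured by an electron-rich arene of a second molecule, or may lose the C3 proton irreversibly; HBr may add to the stilbene. The fallback changes the protecting group to benzyl, which is cleaved at −78 °C; it sets out from 10 and rejoins at 18.
- Nucleophilic demethylation of 10 with NaSEt in DMF at 130 °C gives 6-[(E)-4-hydroxystyryl]benzofuran-4-ol F8, and BnBr/K2CO3 gives 4-(benzyloxy)-6-[(E)-4-(benzyloxy)styryl]benzofuran F9.
- Commercial 3,5-bis(benzyloxy)phenol with Tf2O/pyridine gives 3,5-bis(benzyloxy)phenyl trifluoromethanesulfonate F10.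
- 4-Bromoresorcinol with BnBr/K2CO3 gives 2,4-bis(benzyloxy)-1-bromobenzene F11, and Miyaura borylation (bis(pinacolato)diboron, PdCl2[1,1′-bis(diphenylphosphino)ferrocene], KOAc, dioxane, 90 °C) gives 2-[2,4-bis(benzyloxy)phenyl]-4,4,5,5-tetramethyl-1,3,2-dioxaborolane F12.
- The conditions of step 8 applied to F9, F12 and F10 should give the hexabenzyl boronic ester F13, and n-Bu4NF·3H2O the hexabenzyl ether F14.
- BCl3 with pentamethylbenzene in CH2Cl2 at −78 °C removes the six benzyl groups to give 18. The arene scavenger traps the benzyl cations, and the temperature is far below that needed for methyl ethers.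

**Step 6.** Prolonged heating at 190 °C with copper may isomerise or degrade the stilbene, or decarboxylation may stay incomplete. The fallback replaces steps 4 to 6; it sets out from 6 and rejoins at 10. Alkylation of 6 with chloroacetic acid and NaOH gives 2-{2-formyl-3-methoxy-5-[(E)-4-methoxystyryl]phenoxy}acetic acid F15. Heating F15 with Ac2O, NaOAc and AcOH effects a Perkin-type cyclisation with loss of CO2 and gives 10 directly.

## Further compounds

F1 | step 8 | 2-[(2,4-dimethoxybenzyl)oxy]-6-methoxy-4-[(E)-4-methoxystyryl]benzaldehyde | COc1ccc(/C=C/c2cc(OC)c(C=O)c(OCc3ccc(OC)cc3OC)c2)cc1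
F2 | step 8 | (3,5-dimethoxyphenyl){2-[(2,4-dimethoxybenzyl)oxy]-6-methoxy-4-[(E)-4-methoxystyryl]phenyl}methanol (racemic) | COc1ccc(/C=C/c2cc(OC)c(C(O)c3cc(OC)cc(OC)c3)c(OCc3ccc(OC)cc3OC)c2)cc1
F3 | step 8 | (3,5-dimethoxyphenyl){2-[(2,4-dimethoxybenzyl)oxy]-6-methoxy-4-[(E)-4-methoxystyryl]phenyl}methanone | COc1ccc(/C=C/c2cc(OC)c(C(=O)c3cc(OC)cc(OC)c3)c(OCc3ccc(OC)cc3OC)c2)cc1
F4 | step 8 | hydrazone of F3 | COc1ccc(/C=C/c2cc(OC)c(C(=NN)c3cc(OC)cc(OC)c3)c(OCc3ccc(OC)cc3OC)c2)cc1
F5 | step 8 | (3,5-dimethoxyphenyl){2-[(2,4-dimethoxybenzyl)oxy]-6-methoxy-4-[(E)-4-methoxystyryl]phenyl}diazomethane | COc1ccc(/C=C/c2cc(OC)c(C(=[N+]=[N-])c3cc(OC)cc(OC)c3)c(OCc3ccc(OC)cc3OC)c2)cc1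
F6 | step 8 | (2R,3S)-2-(2,4-dimethoxyphenyl)-3-(3,5-dimethoxyphenyl)-4-methoxy-6-[(E)-4-methoxystyryl]-2,3-dihydrobenzofuran (cis) | COc1ccc(/C=C/c2cc(OC)c3c(c2)O[C@@H](c2ccc(OC)cc2OC)[C@H]3c2cc(OC)cc(OC)c2)cc1
F7 | step 9 | 2-[(2S,3S)-2-(2,4-dimethoxyphenyl)-3-(3,5-dimethoxyphenyl)-4-methoxy-6-[(E)-4-methoxystyryl]-2,3-dihydrobenzofuran-2-yl]-1,3,2-benzodioxaborole | COc1ccc(/C=C/c2cc(OC)c3c(c2)O[C@](B2Oc4ccccc4O2)(c2ccc(OC)cc2OC)[C@H]3c2cc(OC)cc(OC)c2)cc1
F8 | step 10 | 6-[(E)-4-hydroxystyryl]benzofuran-4-ol | Oc1ccc(/C=C/c2cc(O)c3ccoc3c2)cc1
F9 | step 10 | 4-(benzyloxy)-6-[(E)-4-(benzyloxy)styryl]benzofuran | C(Oc1ccc(/C=C/c2cc(OCc3ccccc3)c3ccoc3c2)cc1)c1ccccc1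
F10 | step 10 | 3,5-bis(benzyloxy)phenyl trifluoromethanesulfonate | O=S(=O)(Oc1cc(OCc2ccccc2)cc(OCc2ccccc2)c1)C(F)(F)F
F11 | step 10 | 2,4-bis(benzyloxy)-1-bromobenzene | Brc1ccc(OCc2ccccc2)cc1OCc1ccccc1
F12 | step 10 | 2-[2,4-bis(benzyloxy)phenyl]-4,4,5,5-tetramethyl-1,3,2-dioxaborolane | CC1(C)OB(c2ccc(OCc3ccccc3)cc2OCc2ccccc2)OC1(C)C
F13 | step 10 | 2-[(2S,3S)-4-(benzyloxy)-2-[2,4-bis(benzyloxy)phenyl]-3-[3,5-bis(benzyloxy)phenyl]-6-[(E)-4-(benzyloxy)styryl]-2,3-dihydrobenzofuran-2-yl]-4,4,5,5-tetramethyl-1,3,2-dioxaborolane | c1ccccc1COc1ccc(/C=C/c2cc(OCc4ccccc4)c3c(c2)O[C@](B2OC(C)(C)C(C)(C)O2)(c2ccc(OCc4ccccc4)cc2OCc2ccccc2)[C@H]3c2cc(OCc4ccccc4)cc(OCc4ccccc4)c2)cc1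
F14 | step 10 | (2S,3S)-4-(benzyloxy)-2-[2,4-bis(benzyloxy)phenyl]-3-[3,5-bis(benzyloxy)phenyl]-6-[(E)-4-(benzyloxy)styryl]-2,3-dihydrobenzofuran | c1ccccc1COc1ccc(/C=C/c2cc(OCc4ccccc4)c3c(c2)O[C@H](c2ccc(OCc4ccccc4)cc2OCc2ccccc2)[C@H]3c2cc(OCc4ccccc4)cc(OCc4ccccc4)c2)cc1
F15 | step 6 | 2-{2-formyl-3-methoxy-5-[(E)-4-methoxystyryl]phenoxy}acetic acid | OC(=O)COc1cc(/C=C/c2ccc(OC)cc2)cc(OC)c1C=O
A1 | alternative 1 | 3-[(2S,3S)-6-bromo-2-(2,4-dimethoxyphenyl)-4-methoxy-2,3-dihydrobenzofuran-3-yl]cyclobut-2-en-1-one | Brc1cc(OC)c2c(c1)O[C@H](c1ccc(OC)cc1OC)[C@H]2C1=CC(=O)C1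
A2 | alternative 1 | 3-[(2S,3S)-6-bromo-2-(2,4-dimethoxyphenyl)-4-methoxy-2,3-dihydrobenzofuran-3-yl]-5-ethoxyphenol | Brc1cc(OC)c2c(c1)O[C@H](c1ccc(OC)cc1OC)[C@H]2c1cc(O)cc(OCC)c1
A3 | alternative 2 | (2S)-7-bromo-2-(2,4-dimethoxyphenyl)-5-methoxychroman-4-one | Brc1cc(OC)c2c(c1)O[C@H](c1ccc(OC)cc1OC)CC2=O
A4 | alternative 2 | methyl (2S,3S)-6-bromo-2-(2,4-dimethoxyphenyl)-4-methoxy-2,3-dihydrobenzofuran-3-carboxylate | Brc1cc(OC)c2c(c1)O[C@H](c1ccc(OC)cc1OC)[C@H]2C(=O)OC
A5 | alternative 3 | 2-[(3,5-dimethoxyphenyl)(4-tolylsulfonyl)methyl]-3-methoxy-5-[(E)-4-methoxystyryl]phenol (racemic) | COc1ccc(/C=C/c2cc(O)c(C(c3cc(OC)cc(OC)c3)S(=O)(=O)c3ccc(C)cc3)c(OC)c2)cc1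
A6 | alternative 3 | trans-1-(2,4-dimethoxybenzyl)-2,5-dimethylthiolan-1-ium tetrafluoroborate (one enantiomer, drawn without its configuration) | CC1CCC(C)[S+]1Cc1ccc(OC)cc1OC.F[B-](F)(F)F
A7 | alternative 3 | (2S,3S)-2-(2,4-dimethoxyphenyl)-3-(3,5-dimethoxyphenyl)-4-methoxy-6-[(E)-4-methoxystyryl]-2,3-dihydrobenzofuran (identical with 17) | COc1ccc(/C=C/c2cc(OC)c3c(c2)O[C@H](c2ccc(OC)cc2OC)[C@H]3c2cc(OC)cc(OC)c2)cc1
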